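**Plan**

Eudesmane numbering is used: ring A = C1–C5/C10, ring B = C5–C10, side chain C11(=C13)–C12O2Me on C7, C14 on C10, C15 on C4.
- **Cuts:** C11=C13 (olefination); C7–C11 together with the C4–OH/C5=C6 array (back to a 4,5‑epoxy‑6‑ene); the O3 ester; C4=C5 (aldol); C5–C6/C6–C7 (C6 taken out of ring B); C1–C2 (Michael).
- **Forward:** C10 is made quaternary on a cyclopentanone that holds C5, C7, C8, C9 and C10. C6 is added as a cyclopropane apex across C5=C7, and oxidative cleavage of the C5–C7 zero bridge enlarges this ring to ring B. Ring A is then closed by aldol condensation.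
- **Enabling feature:** in ring B, C5 sits next to the hydrogen‑free quaternary C10 and heads the allyl triad C5=C6–C7. A C5 ketone can therefore enolise only towards C7, so the inserted carbon can only become C6. The enlargement also leaves a leaving group on C7, which is the 6,7‑unsaturation from which the triad is later drawn.
- **Stereochemistry:** C10 comes from (R)‑1‑phenylethylamine (both enantiomers of the ketone converge). C3 is set by hydride attack anti to C14, C4 by OH‑directed epoxidation, and C7 by double inversion at palladium, cis to the epoxide oxygen. The Z‑angelate is brought in intact.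

Key step: step 6

Assumption: angelic anhydride is taken as a commercial reagent; α/β refer to the usual eudesmane drawing with C14 on the β face.

**Step 1**
Reactants: 1 2‑methylcyclopentanone (racemic); 2 (R)‑1‑phenylethylamine
Product: 3 (R)‑N‑(2‑methylcyclopentylidene)‑1‑phenylethanamine
Conditions: TsOH (cat.), toluene, reflux, Dean–Stark
Reagents that add atoms: none
Why: Acid‑catalysed imine condensation with azeotropic removal of water; the ring stereocentre needs no control because it is erased in the imine–enamine equilibrium used in step 2.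

**Step 2**
Reactants: 3 imine; 4 pent‑1‑en‑3‑one (ethyl vinyl ketone)
Product: 6 (S)‑2‑methyl‑2‑(3‑oxopentyl)cyclopentan‑1‑one, via Michael adduct imine 5 (not isolated)
Conditions: THF, rt; then 20 % aq AcOH, rt
Reagents that add atoms: water, O
Why: Deracemising asymmetric Michael addition of the more substituted secondary enamine tautomer (chiral‑imine method): C–C bond formation with concerted N–H transfer in a chair‑like aza‑ene transition state occurs on the enamine face anti to the phenyl group, so both enantiomers of 1 converge on the (S)‑quaternary centre C10, and mild hydrolysis frees the diketone.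

**Step 3**
Reactants: 6 diketone
Product: 7 2‑[2‑(2‑ethyl‑1,3‑dioxolan‑2‑yl)ethyl]‑2‑methylcyclopentan‑1‑one (C10 as in 6)
Conditions: (TMSOCH2)2, TMSOTf (cat.), CH2Cl2, −78 °C
Reagents that add atoms: 1,2‑bis(trimethylsilyloxy)ethane, C[Si](C)(C)OCCO[Si](C)(C)C
Why: Chemoselective silyl‑triflate‑catalysed acetalisation: the open‑chain ketone reacts at low temperature, whereas the ring ketone next to the quaternary carbon is neopentyl‑like and should stay free.

**Step 4**
Reactants: 7 keto ketal
Product: 8 trimethylsilyl enol ether C5(OTMS)=C7 of 7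
Conditions: LDA, THF, −78 °C; TMSCl
Reagents that add atoms: chlorotrimethylsilane, C[Si](C)(C)Cl
Why: Kinetic enolate formation and O‑silylation; C10 bears no hydrogen, so only the C5=C7 enol ether can form.

**Step 5**
Reactants: 8 silyl enol ether
Product: 9 1‑(trimethylsilyloxy)bicyclo[3.1.0]hexane (cyclopropane C5/C6/C7; both cyclopropane faces; C10 as in 6)
Conditions: Et2Zn, CH2I2, Et2O, 0 °C to rt
Reagents that add atoms: diiodomethane, ICI
Why: Simmons–Smith cyclopropanation (Furukawa variant) of the electron‑rich enol ether brings in C6; facial selectivity is irrelevant because the C5 and C7 stereocentres are erased later.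

**Step 6**
Reactants: 9 siloxycyclopropane
Product: 10 5‑chloro‑2‑[2‑(2‑ethyl‑1,3‑dioxolan‑2‑yl)ethyl]‑2‑methylcyclohexan‑1‑one (Cl on C7, both epimers; C10 as in 6)
Conditions: FeCl3 (2.2 equiv), DMF, 0 °C to rt
Reagents that add atoms: iron(III) chloride, Cl[Fe](Cl)Cl
Why: Iron(III) removes the silyl group to give an iron cyclopropanolate, inner‑sphere one‑electron oxidation gives the cyclopropyloxy radical, β‑scission cuts the zero bridge C5–C7, and the resulting β‑keto radical at C7 is chlorinated by ligand transfer from a second FeCl3. The closest known reaction type is the FeCl3‑mediated one‑carbon enlargement of 1‑siloxybicyclo[n.1.0]alkanes (Saegusa ring expansion), well established for cyclopentanone to cyclohexenone. No ring is closed: the five‑membered ring C5/C7/C8/C9/C10 and the cyclopropane C5/C6/C7 merge into the six‑membered ring B. The only new stereocentre, C7–Cl, is inconsequential because it is erased in step 7, and C10 is not on the radical path and keeps its configuration. The step needs cleavage of C5–C7 rather than C5–C6, which is secured by formation of a secondary instead of a primary radical and by release of the bicyclic strain, while the site of carbon insertion was already fixed by the hydrogen‑free C10. The chloride stores the 6,7‑unsaturation and at the same time masks the enone during closure of ring A.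

**Step 7**
Reactants: 10 chloro keto ketal
Product: 13 (S)‑1,4a‑dimethyl‑4,4a,5,6‑tetrahydronaphthalen‑2(3H)‑one, via chloro diketone 11 (not isolated), via 7‑chloro enone 12 (not isolated)
Conditions: conc. HCl, AcOH, rt to 40 °C; then DBU, CH2Cl2, rt
Reagents that add atoms: water, O
Why: Acid hydrolysis frees the ethyl ketone and acid‑catalysed Robinson‑type aldol condensation (C4 onto the C5 carbonyl, six‑membered ring A) proceeds while excess chloride keeps C6/C7 masked, after which vinylogous E1cB loss of HCl gives the linear 4,6‑dien‑3‑one.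

**Step 8**
Reactants: 13 dienone
Product: 14 (2S,4aS)‑1,4a‑dimethyl‑2,3,4,4a,5,6‑hexahydronaphthalen‑2‑ol (3β‑ol)
Conditions: NaBH4, CeCl3·7H2O, MeOH, −20 °C
Reagents that add atoms: none
Why: Luche 1,2‑reduction; hydride arrives axially on the α face opposite the axial C14 methyl, which should give the quasi‑equatorial 3β‑alcohol (3S).

**Step 9**
Reactants: 14 dienol
Product: 15 4β,5β‑epoxy‑4,10‑dimethyl‑Δ6‑octalin‑3β‑ol (3‑OH, epoxide oxygen and C14 all β)
Conditions: VO(acac)2 (cat.), t‑BuOOH (decane), CH2Cl2, 0 °C
Reagents that add atoms: tert‑butyl hydroperoxide, CC(C)(C)OO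
Why: Hydroxyl‑directed vanadium‑catalysed epoxidation of an allylic alcohol delivers oxygen to C4=C5 on the face of the 3β‑OH, setting C4 (and C5) and leaving the remote C6=C7 bond untouched.

**Step 10**
Reactants: 15 epoxy alcohol; 16 angelic anhydride
Product: 17 3‑O‑angelate of 15
Conditions: LiHMDS, THF, −20 to 0 °C
Reagents that add atoms: none
Why: Acylation of the lithium alkoxide by the anhydride is a stereoconservative angeloylation free of nucleophilic catalysts that isomerise Z to E, and the cis epoxide cannot undergo Payne migration.

**Step 11**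
Reactants: 17 vinyl epoxide; 18 trimethyl phosphonoacetate
Product: 19 methyl 2‑(dimethoxyphosphoryl)‑2‑(3β‑angeloyloxy‑4β‑hydroxy‑eudesm‑5‑en‑7β‑yl)acetate skeleton (both C11 epimers)
Conditions: Pd2(dba)3·CHCl3 (cat.), dppe, THF, rt to 40 °C
Reagents that add atoms: none
Why: Tsuji–Trost alkylation of a vinyl epoxide under neutral conditions: Pd(0) ionises the allylic C5–O bond from the α face, the freed C4 alkoxide deprotonates 18, and the carbanion attacks the less hindered terminus C7 anti to palladium, so one step gives the 4β‑OH, the C5=C6 bond and the 7β C–C bond (7R) by double inversion.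

**Step 12**
Reactants: 19 phosphonate
Product: 20 methyl 3β‑angeloyloxy‑4β‑hydroxyeudesma‑5,11(13)‑dien‑12‑oate (3S,4R,7R,10S), CNP0283268.1
Conditions: aq HCHO (37 %), K2CO3, THF, rt
Reagents that add atoms: formaldehyde, C=O
Why: Horner–Wadsworth–Emmons olefination with formaldehyde under carbonate conditions turns the phosphonoacetate into the α‑methylene ester and is mild enough for the doubly allylic C7–H, the tertiary allylic alcohol and the angelate.

**Compound list**

1 | 2‑methylcyclopentanone (racemic) | CC1CCCC1=O | starting material
2 | (R)‑1‑phenylethylamine | C[C@@H](N)c1ccccc1 | starting material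
3 | (R)‑N‑(2‑methylcyclopentylidene)‑1‑phenylethanamine | CC1CCCC1=N[C@H](C)c1ccccc1 | intermediate
4 | pent‑1‑en‑3‑one | C=CC(=O)CC | starting material
5 | Michael adduct imine | CCC(=O)CC[C@]1(C)CCCC1=N[C@H](C)c1ccccc1 | intermediate
6 | (S)‑2‑methyl‑2‑(3‑oxopentyl)cyclopentan‑1‑one | O=C1CCC[C@@]1(C)CCC(=O)CC | intermediate
7 | side‑chain dioxolane of 6 | O=C1CCC[C@@]1(C)CCC2(CC)OCCO2 | intermediate
8 | trimethylsilyl enol ether of 7 | C[Si](C)(C)OC1=CCC[C@@]1(C)CCC2(CC)OCCO2 | intermediate
9 | 1‑siloxybicyclo[3.1.0]hexane (cyclopropane epimers) | C[Si](C)(C)OC12CC1CC[C@@]2(C)CCC3(CC)OCCO3 | intermediate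
10 | ring‑enlarged β‑chloro ketone ketal | O=C1CC(Cl)CC[C@@]1(C)CCC2(CC)OCCO2 | intermediate
11 | chloro diketone | O=C1CC(Cl)CC[C@@]1(C)CCC(=O)CC | intermediate
12 | 7‑chloro enone | O=C1CC[C@]2(C)CCC(Cl)CC2=C1C | intermediate
13 | (S)‑1,4a‑dimethyl‑4,4a,5,6‑tetrahydronaphthalen‑2(3H)‑one | O=C1CC[C@]2(C)CCC=CC2=C1C | intermediate
14 | (2S,4aS)‑dienol | O[C@H]1CC[C@]2(C)CCC=CC2=C1C | intermediate
15 | 3β‑hydroxy‑4β,5β‑epoxide | O[C@H]1CC[C@]2(C)CCC=C[C@@]23O[C@@]13C | intermediate
16 | angelic anhydride | C/C=C(/C)C(=O)OC(=O)/C(C)=C\C | starting material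
17 | epoxy angelate | C/C=C(/C)C(=O)O[C@H]1CC[C@]2(C)CCC=C[C@@]23O[C@@]13C | intermediate
18 | trimethyl phosphonoacetate | COC(=O)CP(=O)(OC)OC | starting material
19 | 7β‑phosphonoacetate adduct (C11 epimers) | COC(=O)C(P(=O)(OC)OC)[C@H]1C=C2[C@](C)(CC[C@H](OC(=O)/C(C)=C\C)[C@]2(C)O)CC1 | intermediate
20 | CNP0283268.1 | C=C(C(=O)OC)[C@H]1C=C2[C@](C)(CC[C@H](OC(=O)/C(C)=C\C)[C@]2(C)O)CC1 | target

**Totals**

Total step count: 12. Longest linear sequence: 12.

**Steps most likely to fail**

**Step 7.** Hydrogen chloride may be lost before ring A is closed. This would expose the enone to intramolecular conjugate addition of the side‑chain enol (C2 onto C7) and divert material into a bridged skeleton.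
Fallback, from 10 back to 13: the unsaturation is given up and reintroduced after the annulation.
- Hydrogenation of 10 over Pd/C in the presence of triethylamine (elimination, then saturation) should give the saturated keto ketal F1.
- Acid hydrolysis and KOH/MeOH Robinson closure should then give (S)‑1,4a‑dimethyl‑4,4a,5,6,7,8‑hexahydronaphthalen‑2(3H)‑one F2.
- Dehydrogenation with chloranil in refluxing tert‑butanol places the 6,7‑double bond and returns 13.

**Step 11.** Proton transfer to the hindered tertiary alkoxide may be slow, and β‑hydride loss from the π‑allyl complex may compete. Either would erode the alkylation at C7.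
Fallback, from 17 to 20:
- The much more acidic Meldrum's acid is used as pronucleophile with the same palladium catalyst to give the 7β‑(Meldrum's acid‑5‑yl) adduct F4.
- Heating F4 with Eschenmoser's salt in methanol (Mannich reaction, methanolysis, decarboxylative fragmentation) should give the α‑methylene methyl ester 20 directly, so no phosphonate is needed.

**Step 9.** Two failures are possible: Lewis‑acid opening of the labile tertiary vinyl epoxide, or oxidation of the hindered allylic alcohol instead of oxygen transfer to C4=C5.

**Further compounds**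

F1 | step 7 | 2‑[2‑(2‑ethyl‑1,3‑dioxolan‑2‑yl)ethyl]‑2‑methylcyclohexan‑1‑one (C10 as in 6) | O=C1CCCC[C@@]1(C)CCC2(CC)OCCO2
F2 | step 7 | (S)‑1,4a‑dimethyl‑4,4a,5,6,7,8‑hexahydronaphthalen‑2(3H)‑one | O=C1CC[C@]2(C)CCCCC2=C1C
F4 | step 11 | 7β‑(2,2‑dimethyl‑4,6‑dioxo‑1,3‑dioxan‑5‑yl) adduct of 17 | CC1(C)OC(=O)C(C(=O)O1)[C@H]1C=C2[C@](C)(CC[C@H](OC(=O)/C(C)=C\C)[C@]2(C)O)CC1
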